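A small charge of free catalyst, 56 µM, works in the violet flask on 20 mM of starting material, with 18.0 mM of reagent and 20.0 mM of second substrate beside it. The amber run differs by its 40 mM of starting material.

| flask | starting material | second substrate | reagent | free catalyst | remark | time |
|---|---|---|---|---|---|---|
| violet | 20 mM | 20 mM | 18 mM | 56 µM | the very flask that is asked about, followed so far |  |
| amber | 40 mM | 20 mM | 18 mM | 56 µM | run made earlier |  |
| flask | 20 mM | 20.0 mM | 18.0 mM | 56 µM |  | 8.0 d |

- violet (time / h: target / %, starting material / %): 12.0: 21.9, 54.0; 20.0: 30.9, 38.0; 30.0: 38.1, 24.7; 60.0: 46.5, 14.5; 96.0: 47.6, 11.0; 144: 48.8, 8.7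
- amber (time / h: target / %, starting material / %): 2.50: 4.3, 81.3; 5.00: 7.2, 66.9; 8.00: 13.8, 52.3; 10.0: 14.3, 46.9; 12.0: 15.5, 43.5; 15.0: 18.3, 36.0

(each reading ± 1 percentage point)

- Tuesday's: at 8.0 d add reagent, 100% of the amount charged, then wait 15 d
- Friday's: change nothing and wait 15 d more
- Saturday's: at 8.0 d take out 90% of the target then present, then wait 15 d
- Monday's: at 8.0 d add free catalyst, 100% of the amount charged, then wait 15 d

- target taken out counts as made
- additions bring no volume worth counting

* target, in percent of the starting material first charged, at 8.0 d
* the remedy with the largest gain of target, or "none" below 2 percentage points (Tuesday's / Friday's / Saturday's / Monday's / none)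
* target present, with what was taken out counted in, in percent of the starting material first charged, after Tuesday's
* target present, with what was taken out counted in, in percent of the starting material first charged, after Monday's

In violet, the target can be bracketed by following the starting material. A loose upper bound adds the target and starting material read at 144 h, giving 57.5%. The target reading at 96.0 h, 47.6%, serves as the lower bound, since the readings show no fall. The upper bound tightens because the target's gain per hour between 96.0 h and 144 h is slower than between 20.0 h and 30.0 h. Repeating the last gain over the equal stretch to 8.0 d gives an estimated top of 50.0%, which carries the scatter of the readings.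

The target's gain slows in violet while starting material remains, so this reckoning supposes that the 18.0 mM of reagent has ended. Its measure is the reagent yield, the target made per reagent charged, read from violet as 0.529. At that yield, Tuesday's reagent could pay for 47.6%, more than the 8.7% of starting material read last. So this reckoning places Tuesday's below 57.5%, the sum read at 144 h. Monday's adds no reagent, so this reckoning keeps its target inside the bracket.

The forecast gives 49.3%, inside the bracket, and names Tuesday's, with 55% after it and 50.5% after Monday's. Its ground is: “Exhaustion of reagent fits best, at about 2 equivalents per target”.

The flask gives 48.0%, inside the bracket, and Tuesday's gains 7 percentage points, reaching 55.0%; Monday's stays at 48.0%.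

    starting material + free catalyst ⇌ catalyst intermediate A (K = 580 /M, k = 0.300 /M/s)
    reagent + catalyst intermediate A → free catalyst + target (k = 0.560 /M/s)
    second substrate + free catalyst ⇌ catalyst intermediate B (K = 89.0 /M, k = 0.330 /M/s)
    reagent + catalyst intermediate B → free catalyst + second product (k = 0.360 /M/s)
    2 starting material → self-condensation product (k = 2.70 × 10⁻⁴ /M/s)
    starting material + reagent → uncatalysed product (k = 7.60 × 10⁻⁶ /M/s)

In the flask at 192 h, beside the target stand 8.29 mM of second product, while the reagent, the limiting reagent here, has 0% left. The flask's reagent yield comes to 0.533. Tuesday's reagent at the yield 0.529 pays for 47.6%, more than the 7.2% of starting material still free in the flask. The neighbour charged with 5.0 mM of second substrate reaches 66.5%, a reagent yield of 0.739.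

All runs were generated by integration with constants of no real substance; scatter was added.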